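**Retrosynthetic overview**
- Target 22 ⇐ C7=C8 enol triflate 21 (C17 comes from CO) ⇐ 17-nor-8-ketone 19.
- 19 ⇐ pinane-type keto hydrazone 17: radical scission of the C4–C7 cyclobutane bond, then closure of C3–C4. Ring B is the six-membered carbocycle of (+)-verbenone and is only unmasked; ring A is formed last.
- 17 ⇐ B-alkyl Suzuki–Miyaura union (C12–C13) of vinyl ketone 9 with (E)-enol triflate 13; C9 is set by deconjugative protonation, C10 by cuprate addition to verbenone 1, C5 comes from verbenone.
- Enabling feature: the gem-dimethyl carbon C4 sits on C5 and is 1,3 to C7, next to the C8 carbon that carries C17. C4–C5–C6–C7 can therefore be the cyclobutane of a pinane whose ten carbons map onto C4–C10 and C18–C20, and a radical at C8 expels C4 as a tertiary radical placed to close ring A onto C3.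

Key step: step 9

Remark: labdane numbering is used for all intermediates; (1R,5R)-(+)-verbenone is assumed to be available in high enantiomeric purity (commercial material, upgraded if needed).

**Route**

Step 1
Reactants: 1 (1R,5R)-(+)-verbenone; 2 2-(2-bromoethyl)-1,3-dioxolane
Product: 5 4-[2-(1,3-dioxolan-2-yl)ethyl]-3-(1-hydroxyethyl)-4,6,6-trimethylbicyclo[3.1.1]heptan-2-one (C4 chain and C3 group anti to the gem-dimethyl bridge; carbinol epimers), via Grignard reagent 3 (not isolated), via bromomagnesium enolate 4 (not isolated)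
Conditions: 2, Mg, THF, 30 °C; CuBr·SMe2 (10 mol%), THF, −40 °C, then 1; then MeCHO, −78 °C; aq. NH4Cl
Reagents that add atoms: acetaldehyde, CC=O
Why: Copper-catalysed conjugate addition of the Grignard reagent to the β,β-disubstituted enone should occur on the face opposite the gem-dimethyl bridge and so set the quaternary C10 centre (C1 chain trans to the C4 carbon on C5), and the magnesium enolate is trapped by acetaldehyde (tandem conjugate addition–aldol reaction); the two aldol centres are removed in step 2.

Step 2
Reactants: 5 aldol adduct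
Product: 7 4-[2-(1,3-dioxolan-2-yl)ethyl]-3-ethylidene-4,6,6-trimethylbicyclo[3.1.1]heptan-2-one (E/Z mixture), via mesylate 6 (not isolated)
Conditions: MsCl, Et3N, CH2Cl2, 0 °C; then DBU, rt
Reagents that add atoms: none
Why: Mesylation and E1cB elimination complete an aldol condensation and give the α-ethylidene ketone, whose alkene geometry is of no consequence.

Step 3
Reactants: 7 ethylidene enone
Product: 9 4-[2-(1,3-dioxolan-2-yl)ethyl]-3-ethenyl-4,6,6-trimethylbicyclo[3.1.1]heptan-2-one (vinyl syn to the gem-dimethyl bridge and cis to the C10 methyl), via potassium dienolate 8 (not isolated)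
Conditions: KN(SiMe3)2, THF, −78 to −40 °C; then AcOH/THF, −78 °C
Reagents that add atoms: none
Why: Because the α′-carbon is a bridgehead (Bredt's rule) only a γ-proton can be removed, and kinetic α-protonation of the extended dienolate (deconjugative protonation) from the face opposite the gem-dimethyl bridge should set C9 with H on that face and the vinyl group cis to the C10 methyl, as in the target.

Step 4
Reactants: 10 ethyl acetoacetate
Product: 11 ethyl (E)-3-(trifluoromethanesulfonyloxy)but-2-enoate
Conditions: Tf2O, aq. Me4NOH, hexanes, 5 °C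
Reagents that add atoms: trifluoromethanesulfonic anhydride, O=S(=O)(OS(=O)(=O)C(F)(F)F)C(F)(F)F
Why: O-Triflation of the non-chelated tetramethylammonium enolate of the β-keto ester should give the (E)-enol triflate (triflate trans to the ester), which fixes the later C13=C14 geometry.

Step 5
Reactants: 11 (E)-enol triflate ester
Product: 12 (E)-4-hydroxybut-2-en-2-yl trifluoromethanesulfonate
Conditions: i-Bu2AlH, CH2Cl2, −78 °C; aq. KNaC4H4O6
Reagents that add atoms: none
Why: 1,2-Reduction of the conjugated ester with diisobutylaluminium hydride at low temperature should leave the enol triflate and the alkene geometry untouched.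

Step 6
Reactants: 12 (E)-triflate alcohol
Product: 13 (E)-3-(trifluoromethanesulfonyloxy)but-2-en-1-yl 2-methylpropanoate
Conditions: i-PrCOCl, pyridine, CH2Cl2, 0 °C
Reagents that add atoms: 2-methylpropanoyl chloride, CC(C)C(=O)Cl
Why: Acylation of the primary allylic alcohol with the acid chloride installs the isobutyrate of the target.

Step 7
Reactants: 9 vinyl ketone; 13 (E)-enol triflate isobutyrate
Product: 15 (E)-5-{4-[2-(1,3-dioxolan-2-yl)ethyl]-4,6,6-trimethyl-2-oxobicyclo[3.1.1]heptan-3-yl}-3-methylpent-2-en-1-yl 2-methylpropanoate (side chain syn to the gem-dimethyl bridge), via B-alkyl-9-BBN 14 (not isolated)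
Conditions: 9-BBN, THF, rt; then 13, Pd(dppf)Cl2 (5 mol%), K3PO4, DMF/H2O, 40 °C
Reagents that add atoms: none
Why: Anti-Markovnikov hydroboration of the monosubstituted alkene (the hindered ketone is left) and B-alkyl Suzuki–Miyaura coupling with retention of the triflate geometry should give the 13E side chain, oxidative addition into the vinyl triflate being much faster than ionization of the allylic ester.

Step 8
Reactants: 15 keto acetal
Product: 17 (E)-3-methyl-5-{4,6,6-trimethyl-2-oxo-4-[3-(2-tosylhydrazinylidene)propyl]bicyclo[3.1.1]heptan-3-yl}pent-2-en-1-yl 2-methylpropanoate, via keto aldehyde 16 (not isolated)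
Conditions: TsNHNH2, TsOH·H2O (10 mol%), THF/H2O, 40 °C
Reagents that add atoms: 4-methylbenzenesulfonohydrazide, Cc1ccc(cc1)S(=O)(=O)NN
Why: Acid-catalysed acetal hydrolysis and hydrazone formation at the unhindered aldehyde should proceed while the neopentyl-type ketone does not condense.

Step 9
Reactants: 17 keto tosylhydrazone
Product: 19 (E)-3-methyl-5-[(1R,4aS,8aS)-5,5,8a-trimethyl-2-oxodecahydronaphthalen-1-yl]pent-2-en-1-yl 2-methylpropanoate, via tributylstannyl enol ether sulfonylhydrazide 18 (not isolated)
Conditions: Bu3SnH (slow addition), AIBN (cat.), PhH, 80 °C, high dilution; then NaOAc·3H2O, EtOH, 75 °C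
Reagents that add atoms: none
Why: Proposed new method: Bu3Sn• adds to the carbonyl oxygen at C8 to give an O-stannyl ketyl that is a cyclobutylcarbinyl radical, so that strain-driven β-scission of the C7–C4 bond (the cyclobutane bond to the gem-dimethyl carbon) releases the tertiary C4 radical and the C7=C8 tin enolate; the C4 radical then adds to the hydrazone carbon C3, the N-radical takes H from Bu3SnH (chain), and warming with NaOAc expels sulfinate and N2 from the N-alkyl-N'-sulfonylhydrazine so that C3 ends as CH2. The closest known reaction types are the O-stannyl ketyl ring-opening/cyclization cascades of α-cyclopropyl ketones, the radical ring opening of pinane cyclobutanes (β-pinene type) and the reductive radical alkylation of sulfonylhydrazones with loss of N2 (Caglioti-type decomposition). Ring A closes in the 6-exo-trig mode onto C=N, while ring B is the carbocycle of verbenone and is only unmasked. No new stereocentre is formed at C3 or C4; the trans ring fusion follows from the fixed C5 and C10 centres, whose C4 and C1 branches are trans-diequatorial on ring B, and C9 is not touched because the enolate lies toward C7. The step needs the ketyl to fragment faster than it is reduced or adds to the hydrazone, which the strained bond aligned with the carbonyl π system and the tertiary radical product should secure, and it needs cyclization faster than H transfer to C4, which slow addition of Bu3SnH at high dilution should secure.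

Step 10
Reactants: 19 17-nor-8-ketone
Product: 21 (E)-3-methyl-5-[(1R,4aS,8aS)-5,5,8a-trimethyl-2-(trifluoromethanesulfonyloxy)-1,4,4a,5,6,7,8,8a-octahydronaphthalen-1-yl]pent-2-en-1-yl 2-methylpropanoate, via potassium enolate 20 (not isolated)
Conditions: KN(SiMe3)2, THF, −78 °C; then PhNTf2, −78 to 0 °C
Reagents that add atoms: N-phenylbis(trifluoromethanesulfonimide), O=S(=O)(N(c1ccccc1)S(=O)(=O)C(F)(F)F)C(F)(F)F
Why: Kinetic deprotonation at the C7 methylene (not at the tertiary C9–H next to quaternary C10, and the ester α-H is far less acidic) followed by O-sulfonylation should give the C7=C8 enol triflate regioselectively without touching C9.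

Step 11
Reactants: 21 enol triflate
Product: 22 (1R,4aS,8aS)-5,5,8a-trimethyl-1-[(E)-3-methyl-5-(2-methylpropanoyloxy)pent-3-en-1-yl]-1,4,4a,5,6,7,8,8a-octahydronaphthalene-2-carboxylic acid (target)
Conditions: Pd(OAc)2 (5 mol%), dppf, CO (1 atm), Et3N, DMF/H2O, 50 °C; then dilute HCl
Reagents that add atoms: carbon monoxide, [C-]#[O+]; water, O
Why: Palladium-catalysed hydroxycarbonylation of the vinyl triflate (oxidative addition, CO insertion, hydrolysis of the acylpalladium) should deliver the α,β-unsaturated acid with the alkene fixed at C7=C8; C9 is not epimerizable in the product and the CO atmosphere disfavours ionization of the allylic ester.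

**Compound list**
1 | (1R,5R)-(+)-verbenone [(1R,5R)-4,6,6-trimethylbicyclo[3.1.1]hept-3-en-2-one] | O=C1C=C(C)[C@H]2C[C@@H]1C2(C)C | starting material
2 | 2-(2-bromoethyl)-1,3-dioxolane | BrCCC1OCCO1 | starting material
3 | [2-(1,3-dioxolan-2-yl)ethyl]magnesium bromide | Br[Mg]CCC1OCCO1 | intermediate
4 | bromomagnesium enolate of the conjugate adduct (C10 chain anti to the gem-dimethyl bridge) | Br[Mg]OC1=C[C@@](C)(CCC2OCCO2)[C@H]3C[C@@H]1C3(C)C | intermediate
5 | 4-[2-(1,3-dioxolan-2-yl)ethyl]-3-(1-hydroxyethyl)-4,6,6-trimethylbicyclo[3.1.1]heptan-2-one (carbinol epimers) | O=C1[C@@H](C(C)O)[C@@](C)(CCC2OCCO2)[C@H]3C[C@@H]1C3(C)C | intermediate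
6 | methanesulfonate of 5 | O=C1[C@@H](C(C)OS(C)(=O)=O)[C@@](C)(CCC2OCCO2)[C@H]3C[C@@H]1C3(C)C | intermediate
7 | 4-[2-(1,3-dioxolan-2-yl)ethyl]-3-ethylidene-4,6,6-trimethylbicyclo[3.1.1]heptan-2-one (E/Z mixture) | O=C1C(=CC)[C@@](C)(CCC2OCCO2)[C@H]3C[C@@H]1C3(C)C | intermediate
8 | potassium dienolate of 7 | [K+].[O-]C1=C(C=C)[C@@](C)(CCC2OCCO2)[C@H]3C[C@@H]1C3(C)C | intermediate
9 | 4-[2-(1,3-dioxolan-2-yl)ethyl]-3-ethenyl-4,6,6-trimethylbicyclo[3.1.1]heptan-2-one (vinyl syn to the bridge) | O=C1[C@H](C=C)[C@@](C)(CCC2OCCO2)[C@H]3C[C@@H]1C3(C)C | intermediate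
10 | ethyl acetoacetate (ethyl 3-oxobutanoate) | CCOC(=O)CC(C)=O | starting material
11 | ethyl (E)-3-(trifluoromethanesulfonyloxy)but-2-enoate | C/C(OS(=O)(=O)C(F)(F)F)=C\C(=O)OCC | intermediate
12 | (E)-4-hydroxybut-2-en-2-yl trifluoromethanesulfonate | C/C(OS(=O)(=O)C(F)(F)F)=C\CO | intermediate
13 | (E)-3-(trifluoromethanesulfonyloxy)but-2-en-1-yl 2-methylpropanoate | C/C(OS(=O)(=O)C(F)(F)F)=C\COC(=O)C(C)C | intermediate
14 | B-alkyl-9-BBN from hydroboration of 9 | O=C1[C@H](CCB4C5CCCC4CCC5)[C@@](C)(CCC2OCCO2)[C@H]3C[C@@H]1C3(C)C | intermediate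
15 | (E)-5-{4-[2-(1,3-dioxolan-2-yl)ethyl]-4,6,6-trimethyl-2-oxobicyclo[3.1.1]heptan-3-yl}-3-methylpent-2-en-1-yl 2-methylpropanoate | O=C1[C@H](CC/C(C)=C/COC(=O)C(C)C)[C@@](C)(CCC2OCCO2)[C@H]3C[C@@H]1C3(C)C | intermediate
16 | keto aldehyde from hydrolysis of 15 | O=C1[C@H](CC/C(C)=C/COC(=O)C(C)C)[C@@](C)(CCC=O)[C@H]2C[C@@H]1C2(C)C | intermediate
17 | aldehyde N-tosylhydrazone of 16 | O=C1[C@H](CC/C(C)=C/COC(=O)C(C)C)[C@@](C)(CC/C=N/NS(=O)(=O)c2ccc(C)cc2)[C@H]3C[C@@H]1C3(C)C | intermediate
18 | tributylstannyl enol ether of 19 carrying a 2-tosylhydrazinyl group at C3 | C/C(=C\COC(=O)C(C)C)CC[C@H]1C(O[Sn](CCCC)(CCCC)CCCC)=CC[C@H]2C(C)(C)C(NNS(=O)(=O)c3ccc(C)cc3)CC[C@]12C | intermediate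
19 | (E)-3-methyl-5-[(1R,4aS,8aS)-5,5,8a-trimethyl-2-oxodecahydronaphthalen-1-yl]pent-2-en-1-yl 2-methylpropanoate | C/C(=C\COC(=O)C(C)C)CC[C@H]1C(=O)CC[C@H]2C(C)(C)CCC[C@]12C | intermediate
20 | potassium C7=C8 enolate of 19 | C/C(=C\COC(=O)C(C)C)CC[C@H]1C([O-])=CC[C@H]2C(C)(C)CCC[C@]12C.[K+] | intermediate
21 | C7=C8 enol triflate of 19 | C/C(=C\COC(=O)C(C)C)CC[C@H]1C(OS(=O)(=O)C(F)(F)F)=CC[C@H]2C(C)(C)CCC[C@]12C | intermediate
22 | (5S,9R,10S,13E)-15-(2-methylpropanoyloxy)labda-7,13-dien-17-oic acid | C/C(=C\COC(=O)C(C)C)CC[C@H]1C(C(=O)O)=CC[C@H]2C(C)(C)CCC[C@]12C | target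

**Step count and risks**

Total step count: 11. Longest linear sequence: 8 steps (1, 2, 3, 7, 8, 9, 10, 11; the branch 4, 5, 6, 7–11 is equally long).

Steps most likely to fail:

1. Step 9 (Proposed new method). The O-stannyl ketyl may take up hydrogen or add directly to the hydrazone carbon before the cyclobutane opens, or the tin radical may be consumed by the hydrazone instead of the hindered ketone. The fallback uses known chemistry only, sets out from 15 and comes back at 19. Me3SiI (from Me3SiCl and NaI, MeCN, −20 °C) cleaves the carbonyl-activated cyclobutane bond ionically, a known opening of pinan-2-one-type ketones, and also the dioxolane, giving after aqueous work-up the ring-opened tertiary iodide keto aldehyde F1. Condensation with TsNHNH2 gives the tosylhydrazone F2. Bu3SnH/AIBN then generates the same tertiary C4 radical by iodine abstraction; it closes ring A by 6-exo addition to the hydrazone carbon, and NaOAc/EtOH completes the loss of sulfinate and N2 to give 19.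

2. Step 3. The dienolate may be protonated at the γ-carbon (return to 7) or from the bridge-side face, and the strained C9 epimer may re-enolize in later steps. The fallback sets out from 7 and comes back at 9. Allylic oxidation of the ethylidene methyl group (SeO2 cat., t-BuOOH) gives the allylic alcohol F3, and ClCO2Me/pyridine gives the methyl carbonate F4. Palladium-catalysed formate reduction (Pd2(dba)3, PBu3, HCO2H/Et3N, THF; Tsuji–Trost type) then delivers hydride from the metal to the more substituted allyl terminus C9 on the less hindered, metal-bearing face, giving the terminal alkene 9 without an enolate protonation.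

3. Step 11. Zerovalent palladium may ionize the allylic isobutyrate (loss or transposition of the ester), or oxidative addition into the hindered triflate may be slow. The fallback sets out from 19 and comes back at 22. Methanolysis of the isobutyrate (K2CO3, MeOH) gives the hydroxy ketone F5 and silylation (t-BuMe2SiCl, imidazole) gives the silyl ether F6. The same kinetic triflation gives the enol triflate F7, and the same hydroxycarbonylation, now without an allylic ester, gives the silyl-protected acid F8. Desilylation (Bu4NF) gives the hydroxy acid F9, and selective O-acylation with 2-methylpropanoic anhydride/pyridine/DMAP (the mixed anhydride of the acid is hydrolysed on aqueous work-up) gives 22.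

Further compounds
F1 | step 9 | ring-opened tertiary iodide keto aldehyde | C/C(=C\COC(=O)C(C)C)CC[C@H]1C(=O)CC[C@@H](C(C)(C)I)[C@]1(C)CCC=O
F2 | step 9 | aldehyde N-tosylhydrazone of F1 | C/C(=C\COC(=O)C(C)C)CC[C@H]1C(=O)CC[C@@H](C(C)(C)I)[C@]1(C)CC/C=N/NS(=O)(=O)c1ccc(C)cc1
F3 | step 3 | 3-(2-hydroxyethylidene) analogue of 7 | O=C1C(=CCO)[C@@](C)(CCC2OCCO2)[C@H]3C[C@@H]1C3(C)C
F4 | step 3 | methyl carbonate of F3 | O=C1C(=CCOC(=O)OC)[C@@](C)(CCC2OCCO2)[C@H]3C[C@@H]1C3(C)C
F5 | step 11 | hydroxy ketone (de-acylated 19) | C/C(=C\CO)CC[C@H]1C(=O)CC[C@H]2C(C)(C)CCC[C@]12C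
F6 | step 11 | tert-butyldimethylsilyl ether of F5 | C/C(=C\CO[Si](C)(C)C(C)(C)C)CC[C@H]1C(=O)CC[C@H]2C(C)(C)CCC[C@]12C
F7 | step 11 | C7=C8 enol triflate of F6 | C/C(=C\CO[Si](C)(C)C(C)(C)C)CC[C@H]1C(OS(=O)(=O)C(F)(F)F)=CC[C@H]2C(C)(C)CCC[C@]12C
F8 | step 11 | silyl-protected 7-en-17-oic acid | C/C(=C\CO[Si](C)(C)C(C)(C)C)CC[C@H]1C(C(=O)O)=CC[C@H]2C(C)(C)CCC[C@]12C
F9 | step 11 | (5S,9R,10S,13E)-15-hydroxylabda-7,13-dien-17-oic acid | C/C(=C\CO)CC[C@H]1C(C(=O)O)=CC[C@H]2C(C)(C)CCC[C@]12C
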